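**Assumptions (one line each):** The (S)-4-benzyloxazolidinone auxiliary is assumed to steer both α-carbons as in Evans alkylation, which gives the (R,R) dimer. Catechol mono-methylation is accepted with chromatographic separation from veratrole.

## Retrosynthetic overview
- Hanultarin is the 9-O-feruloyl ester of (R,R)-secoisolariciresinol. It disconnects at the ester into the MOM-protected C2-symmetric diol (used in excess) and MOM-ferulic acid.
- The diol comes from LiBH4 cleavage of a homochiral bis-imide. The bis-imide comes from oxidative homocoupling of two identical Evans enolates of a 3-arylpropanoyl imide, which forms C8–C8′ and sets both stereocentres.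
- That imide comes from a Heck reaction of the aryl bromide with N-acryloyl oxazolidinone followed by hydrogenation. The aryl bromide comes from guaiacol, which comes from catechol.
- MOM-ferulic acid comes from Knoevenagel–Doebner condensation of MOM-vanillin. Vanillin is made from guaiacol and glyoxylic acid.
- No ring is constructed in the route. The three benzene rings are carried in from catechol, and the oxazolidinone is a temporary, recovered auxiliary.

## Forward route

**Step 1**
Reactants: 1 catechol
Product: 2 guaiacol (2-methoxyphenol)
Conditions: Me2SO4 (1 equiv), NaOH (1 equiv), H2O, 0 → 50 °C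
Reagents that add atoms: dimethyl sulfate, COS(=O)(=O)OC
Why: Mono-O-methylation of the phenolate (Williamson) is controlled by using one equivalent of base and methylating agent. No stereocentre is involved.

**Step 2**
Reactants: 2 guaiacol
Product: 3 4-bromo-2-methoxyphenol
Conditions: NBS (1.0 equiv), CH2Cl2, −78 °C → rt
Reagents that add atoms: N-bromosuccinimide, O=C1CCC(=O)N1Br
Why: Electrophilic aromatic bromination goes para to the more strongly activating OH.

**Step 3**
Reactants: 3
Product: 4 4-bromo-2-methoxy-1-(methoxymethoxy)benzene
Conditions: MOMCl, i-Pr2NEt, CH2Cl2, 0 °C → rt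
Reagents that add atoms: chloromethyl methyl ether, COCCl
Why: The MOM ether survives enolate, Pd, hydrogenation and borohydride conditions and is removed by acid at the end (protecting-group installation).

**Step 4**
Reactants: 5 acryloyl chloride
Product: 6 (S)-3-acryloyl-4-benzyloxazolidin-2-one
Conditions: (S)-4-benzyloxazolidin-2-one, n-BuLi, THF, −78 °C; then acryloyl chloride
Reagents that add atoms: (S)-4-benzyloxazolidin-2-one (recoverable chiral auxiliary), O=C1N[C@@H](Cc2ccccc2)CO1
Why: N-acylation of the lithiated oxazolidinone attaches the chiral auxiliary that later controls the C8/C8′ configuration.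

**Step 5**
Reactants: 4 aryl bromide; 6 acryloyl imide
Product: 7 (S)-4-benzyl-3-[(E)-3-(3-methoxy-4-(methoxymethoxy)phenyl)acryloyl]oxazolidin-2-one
Conditions: Pd(OAc)2, P(o-tol)3, Et3N, DMF, 100 °C
Reagents that add atoms: none
Why: Mizoroki–Heck coupling of an aryl bromide with an activated acrylamide gives the E-cinnamoyl imide; the alkene is removed in the next step, so no stereocentre is set here.

**Step 6**
Reactants: 7
Product: 8 (S)-4-benzyl-3-[3-(3-methoxy-4-(methoxymethoxy)phenyl)propanoyl]oxazolidin-2-one
Conditions: H2 (1 atm), 10% Pd/C, EtOAc, rt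
Reagents that add atoms: none
Why: Catalytic hydrogenation reduces the conjugated C=C selectively; the aryl MOM ether, the imide and the auxiliary C–C bonds are untouched.

**Step 7 (key coupling)**
Reactants: 8 (two molecules)
Product: 9 bis-imide of (2R,3R)-2,3-bis[(3-methoxy-4-MOMO-phenyl)methyl]succinic acid with (S)-4-benzyloxazolidinone
Conditions: NaHMDS (1.05 equiv), THF, −78 °C, 1 h; then Fe(acac)3 (1.1 equiv), −78 °C → rt
Reagents that add atoms: none
Why: Oxidative enolate homocoupling joins two identical halves at C8–C8′. The chelated Z-sodium enolate is shielded by the benzyl group on one face, so both α-carbons couple from the open face, as in Evans alkylation, and the homochiral (R,R) pair is favoured; minor diastereomers are removed by chromatography.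

**Step 8**
Reactants: 9
Product: 10 (2R,3R)-2,3-bis[(3-methoxy-4-MOMO-phenyl)methyl]butane-1,4-diol
Conditions: LiBH4 (4 equiv), MeOH (4 equiv), Et2O, 0 °C → rt
Reagents that add atoms: none (the auxiliary is released and recovered)
Why: Borohydride cleaves each N-acyl oxazolidinone to the primary alcohol without touching the non-enolisable α-stereocentres; the MOM ethers are stable.

**Step 9**
Reactants: 2 guaiacol; 11 glyoxylic acid
Product: 12 4-hydroxy-3-methoxymandelic acid (racemic)
Conditions: HCOCO2H (aq.), NaOH, H2O, rt, 48 h
Reagents that add atoms: none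
Why: Base-mediated electrophilic hydroxyalkylation of the guaiacolate occurs para to O−; the new carbinol stereocentre is lost in the next step.

**Step 10**
Reactants: 12
Product: 13 vanillin
Conditions: cat. Cu(OH)2, NaOH, O2 (air), H2O, 80 °C; then HCl
Reagents that add atoms: none
Why: Copper-catalysed aerobic oxidative decarboxylation of the mandelate gives the aldehyde.

**Step 11**
Reactants: 13
Product: 14 3-methoxy-4-(methoxymethoxy)benzaldehyde
Conditions: MOMCl, i-Pr2NEt, CH2Cl2, 0 °C → rt
Reagents that add atoms: chloromethyl methyl ether, COCCl
Why: Phenol protection as the same MOM ether used elsewhere, so one acid step removes all of them at the end.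

**Step 12**
Reactants: 14; 15 malonic acid
Product: 16 (E)-3-(3-methoxy-4-(methoxymethoxy)phenyl)acrylic acid (MOM-ferulic acid)
Conditions: pyridine, cat. piperidine, 90 °C
Reagents that add atoms: none
Why: Knoevenagel–Doebner condensation with decarboxylation gives the thermodynamically favoured E-cinnamic acid.

**Step 13**
Reactants: 10 diol (2.5 equiv); 16 acid (limiting)
Product: 17 mono-feruloyl ester of 10, (2R,3R)-4-hydroxy-2,3-bis[(3-methoxy-4-MOMO-phenyl)methyl]butyl (E)-3-(3-methoxy-4-MOMO-phenyl)acrylate
Conditions: EDC·HCl, DMAP (cat.), CH2Cl2, 0 °C → rt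
Reagents that add atoms: none
Why: Steglich esterification with the C2-symmetric diol in excess favours the mono-ester, and the unreacted diol is recovered; neither stereocentre is touched.

**Step 14**
Reactants: 17
Product: 18 Hanultarin
Conditions: 2 M HCl, THF/i-PrOH (1:1), 50 °C, 12 h, dark
Reagents that add atoms: none
Why: Acid hydrolysis of the three aryl MOM ethers; the secondary alcohol solvent traps the oxocarbenium ion, and the primary cinnamate ester, the E-alkene and the stereocentres are unaffected.

## Compound list
1 | catechol | Oc1ccccc1O | starting material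
2 | guaiacol | COc1ccccc1O | intermediate
3 | 4-bromo-2-methoxyphenol | COc1cc(Br)ccc1O | intermediate
4 | 4-bromo-2-methoxy-1-(methoxymethoxy)benzene | COCOc1ccc(Br)cc1OC | intermediate
5 | acryloyl chloride | C=CC(=O)Cl | starting material
6 | (S)-3-acryloyl-4-benzyloxazolidin-2-one | C=CC(=O)N1[C@@H](Cc2ccccc2)COC1=O | intermediate
7 | (S)-4-benzyl-3-[(E)-cinnamoyl]oxazolidinone, aryl = 3-OMe-4-OMOM | COCOc1ccc(/C=C/C(=O)N2[C@@H](Cc3ccccc3)COC2=O)cc1OC | intermediate
8 | saturated 3-arylpropanoyl imide | COCOc1ccc(CCC(=O)N2[C@@H](Cc3ccccc3)COC2=O)cc1OC | intermediate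
9 | (R,R)-2,3-bis(arylmethyl)succinyl bis-imide | O=C(N1[C@@H](Cc2ccccc2)COC1=O)[C@H](Cc1ccc(OCOC)c(OC)c1)[C@@H](Cc1ccc(OCOC)c(OC)c1)C(=O)N1[C@@H](Cc2ccccc2)COC1=O | intermediate
10 | (2R,3R)-bis-MOM secoisolariciresinol | OC[C@H](Cc1ccc(OCOC)c(OC)c1)[C@H](CO)Cc1ccc(OCOC)c(OC)c1 | intermediate
11 | glyoxylic acid | O=CC(=O)O | starting material
12 | 4-hydroxy-3-methoxymandelic acid | COc1cc(C(O)C(=O)O)ccc1O | intermediate
13 | vanillin | COc1cc(C=O)ccc1O | intermediate
14 | 3-methoxy-4-(methoxymethoxy)benzaldehyde | COCOc1ccc(C=O)cc1OC | intermediate
15 | malonic acid | OC(=O)CC(=O)O | starting material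
16 | MOM-ferulic acid | COCOc1ccc(/C=C/C(=O)O)cc1OC | intermediate
17 | tris-MOM mono-feruloyl ester | COCOc1ccc(/C=C/C(=O)OC[C@H](Cc2ccc(OCOC)c(OC)c2)[C@H](CO)Cc2ccc(OCOC)c(OC)c2)cc1OC | intermediate
18 | Hanultarin | COc1cc(/C=C/C(=O)OC[C@H](Cc2ccc(O)c(OC)c2)[C@H](CO)Cc2ccc(O)c(OC)c2)ccc1O | target

## Totals
- **Total steps:** 14
- **Longest linear sequence:** 9 (steps 1, 2, 3, 5, 6, 7, 8, 13, 14)

## Three steps most likely to fail
1. **Step 7 (oxidative homocoupling):** The dr, the yield, or the facial sense (the (R,R) assumption) may be poor. Fallback: a stepwise route to the same diol 10. Evans-alkylate 8 with methyl bromoacetate, reduce with LiBH4 and lactonise to the (R)-β-arylmethyl-butyrolactone. Benzylate its enolate trans with the benzyl bromide made from 14, then reduce with LiAlH4. If the wrong enantiomer forms, use the (R)-auxiliary.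
2. **Step 14 (triple MOM removal):** The ester may transesterify or hydrolyse, or formaldehyde may alkylate the electron-rich rings. Fallback: remove the MOM groups at the diol stage (10) to give (R,R)-secoisolariciresinol. Then feruloylate the primary OH chemoselectively with vinyl ferulate and Novozym 435, with no phenol protection and no final acid step.
3. **Step 5 (Heck on an electron-rich aryl bromide with an acryloyl imide):** The acryloyl imide may polymerise or undergo Michael additions, giving a low yield. Fallback: avoid palladium and acylate the auxiliary with acid 16 (PivCl, Et3N, LiCl) to give 7 directly.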